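**Retrosynthetic overview**
- Target ⇐ hydrogenolysis of a tris-benzyl ether. The tertiary carbinol comes from a methyl propanoate side chain plus MeMgBr, with the 3-formyl group parked as CH2OH during that addition.
- 2-Aryl-3-formylbenzofuran ⇐ acid-induced MOM loss and cyclodehydration of a 1,2-diaryl-3,3-dimethoxypropan-1-one, itself from the oxidative 1,2-aryl shift of a chalcone. The furan is the only ring built; both benzene rings are bought.
- Chalcone ⇐ Claisen–Schmidt aldol condensation of 2,4-bis(benzyloxy)acetophenone with a fully substituted benzaldehyde (key C–C bond, joins the two halves).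
- Benzaldehyde ⇐ 5-methoxyresorcinol. The first CHO becomes the benzylic carbon of the side chain (Wittig, H2); its para-OH is masked as MOM (future ring O) and its ortho-OH directs the second formylation, then is benzylated (future 4-OH).

Assumption: the target has no stereocentre (it is achiral), so no enantiocontrol is needed; the only stereo-elements are E-alkenes in intermediates.

**Route**

Step 1
Reactants: 1 5-methoxyresorcinol
Product: 3 2,4-dihydroxy-6-methoxybenzaldehyde, via aryl iminium chloride 2 (not isolated)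
Conditions: POCl3 (1.2 eq), DMF (3 eq), MeCN, 0 °C → rt; then H2O, 50 °C
Reagents that add atoms: N,N-dimethylformamide CN(C)C=O; water O
Why: Vilsmeier–Haack formylation attacks one of the two equivalent positions para to one OH and ortho to the other, and the minor 2,6-dihydroxy isomer is removed by crystallisation or chromatography.

Step 2
Reactants: 3 2,4-dihydroxy-6-methoxybenzaldehyde
Product: 4 2-hydroxy-6-methoxy-4-(methoxymethoxy)benzaldehyde
Conditions: MOMCl (1.05 eq), K2CO3 (1.5 eq), acetone, 0 °C → rt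
Reagents that add atoms: chloromethyl methyl ether COCCl
Why: Williamson-type etherification is selective for the more acidic para-OH because the ortho-OH is locked in a hydrogen bond to the aldehyde.

Step 3
Reactants: 4 2-hydroxy-6-methoxy-4-(methoxymethoxy)benzaldehyde
Product: 5 methyl (E)-3-[2-hydroxy-6-methoxy-4-(methoxymethoxy)phenyl]prop-2-enoate
Conditions: Ph3P=CHCO2Me (1.5 eq), toluene, 70 °C
Reagents that add atoms: methyl (triphenylphosphoranylidene)acetate COC(=O)C=P(c1ccccc1)(c1ccccc1)c1ccccc1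
Why: Wittig olefination with a stabilised ylide tolerates the free phenol and gives the E-cinnamate, which cannot lactonise.

Step 4
Reactants: 5 methyl (E)-3-[2-hydroxy-6-methoxy-4-(methoxymethoxy)phenyl]prop-2-enoate
Product: 6 methyl 3-[2-hydroxy-6-methoxy-4-(methoxymethoxy)phenyl]propanoate
Conditions: H2 (1 atm), 10% Pd/C, EtOAc, rt
Reagents that add atoms: none
Why: Catalytic hydrogenation of the conjugated alkene leaves the MOM ether, ester and arene untouched.

Step 5
Reactants: 6 methyl 3-[2-hydroxy-6-methoxy-4-(methoxymethoxy)phenyl]propanoate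
Product: 8 methyl 3-[3-formyl-2-hydroxy-6-methoxy-4-(methoxymethoxy)phenyl]propanoate, via salicyl alcohol 7 (not isolated)
Conditions: MgCl2 (2 eq), Et3N (4 eq), (CH2O)n (6 eq), MeCN, 80 °C; cold aq citric acid
Reagents that add atoms: paraformaldehyde (formaldehyde) C=O
Why: Magnesium-phenoxide-directed ortho-formylation (Casnati–Skattebøl) delivers CHO only to the single free position ortho to the one free OH, which lies between that OH and the OMOM group.

Step 6
Reactants: 8 methyl 3-[3-formyl-2-hydroxy-6-methoxy-4-(methoxymethoxy)phenyl]propanoate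
Product: 9 methyl 3-[2-(benzyloxy)-3-formyl-6-methoxy-4-(methoxymethoxy)phenyl]propanoate
Conditions: BnBr (1.3 eq), K2CO3 (2 eq), DMF, 50 °C
Reagents that add atoms: benzyl bromide BrCc1ccccc1
Why: Williamson O-benzylation caps the chelated phenol, so the two oxygens ortho to the aldehyde are now differentiated (acid-stable Bn versus acid-labile MOM).

Step 7
Reactants: 10 2,4-dihydroxyacetophenone
Product: 11 1-[2,4-bis(benzyloxy)phenyl]ethanone
Conditions: BnBr (2.4 eq), K2CO3 (3 eq), DMF, 70 °C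
Reagents that add atoms: benzyl bromide BrCc1ccccc1
Why: Exhaustive Williamson benzylation gives base- and acid-stable phenol protection that is removed at the very end by hydrogenolysis.

Step 8
Reactants: 9 methyl 3-[2-(benzyloxy)-3-formyl-6-methoxy-4-(methoxymethoxy)phenyl]propanoate; 11 1-[2,4-bis(benzyloxy)phenyl]ethanone
Product: 14 3-[2-(benzyloxy)-3-{(E)-3-[2,4-bis(benzyloxy)phenyl]-3-oxoprop-1-en-1-yl}-6-methoxy-4-(methoxymethoxy)phenyl]propanoic acid, via aldehyde acid 12 (not isolated), via racemic aldol adduct 13 (not isolated)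
Conditions: 11 (1.1 eq), KOH (6 eq), EtOH/H2O 5:1, rt, 48 h; then 1 M HCl to pH 4, 0 °C
Reagents that add atoms: potassium hydroxide [K+].[OH-]
Why: Claisen–Schmidt aldol condensation of the methyl ketone enolate with the non-enolisable aldehyde, driven by E1cB dehydration to the thermodynamic E-chalcone, while the excess hydroxide deliberately saponifies the side-chain ester.

Step 9
Reactants: 14 3-[2-(benzyloxy)-3-{(E)-3-[2,4-bis(benzyloxy)phenyl]-3-oxoprop-1-en-1-yl}-6-methoxy-4-(methoxymethoxy)phenyl]propanoic acid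
Product: 15 methyl 3-[2-(benzyloxy)-3-{(E)-3-[2,4-bis(benzyloxy)phenyl]-3-oxoprop-1-en-1-yl}-6-methoxy-4-(methoxymethoxy)phenyl]propanoate
Conditions: MeI (1.5 eq), K2CO3 (1.5 eq), DMF, rt
Reagents that add atoms: iodomethane CI
Why: Carboxylate O-alkylation restores the methyl ester under conditions that do not touch the enone or the MOM ether.

Step 10
Reactants: 15 methyl 3-[2-(benzyloxy)-3-{(E)-3-[2,4-bis(benzyloxy)phenyl]-3-oxoprop-1-en-1-yl}-6-methoxy-4-(methoxymethoxy)phenyl]propanoate
Product: 16 racemic methyl 3-[2-(benzyloxy)-3-{1-[2,4-bis(benzyloxy)phenyl]-3,3-dimethoxy-1-oxopropan-2-yl}-6-methoxy-4-(methoxymethoxy)phenyl]propanoate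
Conditions: PhI(OH)OTs (1.2 eq), dry MeOH, rt, 2–4 h; aq NaHCO3
Reagents that add atoms: methanol CO
Why: Hypervalent-iodine oxidative rearrangement of the chalcone, in which the very electron-rich trialkoxyaryl ring undergoes a 1,2-shift from Cβ to Cα and the resulting oxocarbenium is trapped as the dimethyl acetal (the new stereocentre is racemic and is destroyed in step 11).

Step 11
Reactants: 16 racemic methyl 3-[2-(benzyloxy)-3-{1-[2,4-bis(benzyloxy)phenyl]-3,3-dimethoxy-1-oxopropan-2-yl}-6-methoxy-4-(methoxymethoxy)phenyl]propanoate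
Product: 18 methyl 3-{4-(benzyloxy)-2-[2,4-bis(benzyloxy)phenyl]-3-formyl-6-methoxy-1-benzofuran-5-yl}propanoate, via 2-methoxydihydrobenzofuran 17 (not isolated)
Conditions: TsOH·H2O (2 eq), (CF3)2CHOH, rt, 1–2 h; aq NaHCO3
Reagents that add atoms: water O
Why: In this acid cascade MOM is cleaved, the single free phenol first closes on the acetal to give 17, and in ionising HFIP this reopens and recloses on the ketone, after which irreversible cyclodehydration and acetal hydrolysis give the 2-aryl-3-formylbenzofuran; no tertiary alcohol is present yet, so no chroman can form.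

Step 12
Reactants: 18 methyl 3-{4-(benzyloxy)-2-[2,4-bis(benzyloxy)phenyl]-3-formyl-6-methoxy-1-benzofuran-5-yl}propanoate
Product: 19 methyl 3-{4-(benzyloxy)-2-[2,4-bis(benzyloxy)phenyl]-3-(hydroxymethyl)-6-methoxy-1-benzofuran-5-yl}propanoate
Conditions: NaBH4 (1.5 eq), THF/MeOH 4:1, 0 °C
Reagents that add atoms: none
Why: Chemoselective borohydride reduction of the aldehyde in the presence of the ester parks the formyl group at the alcohol level for the Grignard step.

Step 13
Reactants: 19 methyl 3-{4-(benzyloxy)-2-[2,4-bis(benzyloxy)phenyl]-3-(hydroxymethyl)-6-methoxy-1-benzofuran-5-yl}propanoate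
Product: 21 4-{4-(benzyloxy)-2-[2,4-bis(benzyloxy)phenyl]-3-(hydroxymethyl)-6-methoxy-1-benzofuran-5-yl}-2-methylbutan-2-ol, via methyl ketone 20 (not isolated)
Conditions: MeMgBr (5 eq), THF, 0 °C → rt; aq NH4Cl
Reagents that add atoms: methylmagnesium bromide C[Mg]Br
Why: Double Grignard addition to the ester builds the dimethyl carbinol after all strongly acidic steps, with the primary alcohol simply carried as its magnesium alkoxide.

Step 14
Reactants: 21 4-{4-(benzyloxy)-2-[2,4-bis(benzyloxy)phenyl]-3-(hydroxymethyl)-6-methoxy-1-benzofuran-5-yl}-2-methylbutan-2-ol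
Product: 22 4-(benzyloxy)-2-[2,4-bis(benzyloxy)phenyl]-5-(3-hydroxy-3-methylbutyl)-6-methoxy-1-benzofuran-3-carbaldehyde
Conditions: MnO2 (15 eq), CH2Cl2, rt
Reagents that add atoms: none
Why: MnO2 oxidises only the activated heterobenzylic primary alcohol back to the aldehyde and cannot touch the tertiary alcohol.

Step 15
Reactants: 22 4-(benzyloxy)-2-[2,4-bis(benzyloxy)phenyl]-5-(3-hydroxy-3-methylbutyl)-6-methoxy-1-benzofuran-3-carbaldehyde
Product: 23 Ebenfuran V
Conditions: H2 (1 atm), 10% Pd/C, EtOAc, rt, stopped after 3 eq H2; neutral work-up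
Reagents that add atoms: none
Why: Hydrogenolysis of the three aryl benzyl ethers is faster than reduction of the deactivated, vinylogous-formate aldehyde, and the acid-free conditions keep the tertiary alcohol from cyclising onto the freed 4-OH.

**Compound list**
1 | 5-methoxyresorcinol (5-methoxybenzene-1,3-diol) | COc1cc(O)cc(O)c1 | starting material
2 | (2,4-dihydroxy-6-methoxybenzylidene)dimethyliminium chloride | C[N+](C)=Cc1c(O)cc(O)cc1OC.[Cl-] | intermediate (not isolated)
3 | 2,4-dihydroxy-6-methoxybenzaldehyde | COc1cc(O)cc(O)c1C=O | intermediate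
4 | 2-hydroxy-6-methoxy-4-(methoxymethoxy)benzaldehyde | COCOc1cc(O)c(C=O)c(OC)c1 | intermediate
5 | methyl (E)-3-[2-hydroxy-6-methoxy-4-(methoxymethoxy)phenyl]prop-2-enoate | COC(=O)/C=C/c1c(O)cc(OCOC)cc1OC | intermediate
6 | methyl 3-[2-hydroxy-6-methoxy-4-(methoxymethoxy)phenyl]propanoate | COC(=O)CCc1c(O)cc(OCOC)cc1OC | intermediate
7 | methyl 3-[2-hydroxy-3-(hydroxymethyl)-6-methoxy-4-(methoxymethoxy)phenyl]propanoate | COC(=O)CCc1c(O)c(CO)c(OCOC)cc1OC | intermediate (not isolated)
8 | methyl 3-[3-formyl-2-hydroxy-6-methoxy-4-(methoxymethoxy)phenyl]propanoate | COC(=O)CCc1c(O)c(C=O)c(OCOC)cc1OC | intermediate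
9 | methyl 3-[2-(benzyloxy)-3-formyl-6-methoxy-4-(methoxymethoxy)phenyl]propanoate | COC(=O)CCc1c(OCc2ccccc2)c(C=O)c(OCOC)cc1OC | intermediate
10 | 2,4-dihydroxyacetophenone | CC(=O)c1ccc(O)cc1O | starting material
11 | 1-[2,4-bis(benzyloxy)phenyl]ethanone | CC(=O)c1ccc(OCc2ccccc2)cc1OCc1ccccc1 | intermediate
12 | 3-[2-(benzyloxy)-3-formyl-6-methoxy-4-(methoxymethoxy)phenyl]propanoic acid (potassium salt in the flask) | OC(=O)CCc1c(OCc2ccccc2)c(C=O)c(OCOC)cc1OC | intermediate (not isolated)
13 | racemic 3-[2-(benzyloxy)-3-{3-[2,4-bis(benzyloxy)phenyl]-1-hydroxy-3-oxopropyl}-6-methoxy-4-(methoxymethoxy)phenyl]propanoic acid (potassium salt in the flask) | OC(=O)CCc1c(OCc2ccccc2)c(C(O)CC(=O)c2ccc(OCc3ccccc3)cc2OCc2ccccc2)c(OCOC)cc1OC | intermediate (not isolated)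
14 | 3-[2-(benzyloxy)-3-{(E)-3-[2,4-bis(benzyloxy)phenyl]-3-oxoprop-1-en-1-yl}-6-methoxy-4-(methoxymethoxy)phenyl]propanoic acid | OC(=O)CCc1c(OCc2ccccc2)c(/C=C/C(=O)c2ccc(OCc3ccccc3)cc2OCc2ccccc2)c(OCOC)cc1OC | intermediate
15 | methyl 3-[2-(benzyloxy)-3-{(E)-3-[2,4-bis(benzyloxy)phenyl]-3-oxoprop-1-en-1-yl}-6-methoxy-4-(methoxymethoxy)phenyl]propanoate | COC(=O)CCc1c(OCc2ccccc2)c(/C=C/C(=O)c2ccc(OCc3ccccc3)cc2OCc2ccccc2)c(OCOC)cc1OC | intermediate
16 | racemic methyl 3-[2-(benzyloxy)-3-{1-[2,4-bis(benzyloxy)phenyl]-3,3-dimethoxy-1-oxopropan-2-yl}-6-methoxy-4-(methoxymethoxy)phenyl]propanoate | COC(=O)CCc1c(OCc2ccccc2)c(C(C(OC)OC)C(=O)c2ccc(OCc3ccccc3)cc2OCc2ccccc2)c(OCOC)cc1OC | intermediate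
17 | methyl 3-{4-(benzyloxy)-3-[2,4-bis(benzyloxy)benzoyl]-2,6-dimethoxy-2,3-dihydro-1-benzofuran-5-yl}propanoate (racemic, diastereomer mixture) | COC(=O)CCc1c(OC)cc2OC(OC)C(C(=O)c3ccc(OCc4ccccc4)cc3OCc3ccccc3)c2c1OCc1ccccc1 | intermediate (not isolated)
18 | methyl 3-{4-(benzyloxy)-2-[2,4-bis(benzyloxy)phenyl]-3-formyl-6-methoxy-1-benzofuran-5-yl}propanoate | COC(=O)CCc1c(OC)cc2oc(-c3ccc(OCc4ccccc4)cc3OCc3ccccc3)c(C=O)c2c1OCc1ccccc1 | intermediate
19 | methyl 3-{4-(benzyloxy)-2-[2,4-bis(benzyloxy)phenyl]-3-(hydroxymethyl)-6-methoxy-1-benzofuran-5-yl}propanoate | COC(=O)CCc1c(OC)cc2oc(-c3ccc(OCc4ccccc4)cc3OCc3ccccc3)c(CO)c2c1OCc1ccccc1 | intermediate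
20 | 4-{4-(benzyloxy)-2-[2,4-bis(benzyloxy)phenyl]-3-(hydroxymethyl)-6-methoxy-1-benzofuran-5-yl}butan-2-one (magnesium alkoxide in the flask) | CC(=O)CCc1c(OC)cc2oc(-c3ccc(OCc4ccccc4)cc3OCc3ccccc3)c(CO)c2c1OCc1ccccc1 | intermediate (not isolated)
21 | 4-{4-(benzyloxy)-2-[2,4-bis(benzyloxy)phenyl]-3-(hydroxymethyl)-6-methoxy-1-benzofuran-5-yl}-2-methylbutan-2-ol | CC(C)(O)CCc1c(OC)cc2oc(-c3ccc(OCc4ccccc4)cc3OCc3ccccc3)c(CO)c2c1OCc1ccccc1 | intermediate
22 | 4-(benzyloxy)-2-[2,4-bis(benzyloxy)phenyl]-5-(3-hydroxy-3-methylbutyl)-6-methoxy-1-benzofuran-3-carbaldehyde | CC(C)(O)CCc1c(OC)cc2oc(-c3ccc(OCc4ccccc4)cc3OCc3ccccc3)c(C=O)c2c1OCc1ccccc1 | intermediate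
23 | Ebenfuran V, 2-(2,4-dihydroxyphenyl)-4-hydroxy-5-(3-hydroxy-3-methylbutyl)-6-methoxy-1-benzofuran-3-carbaldehyde | COc1cc2oc(-c3ccc(O)cc3O)c(C=O)c2c(O)c1CCC(C)(C)O | target

**Totals**
Total step count: 15. Longest linear sequence: 14 (steps 1–6, then 8–15); step 7 is the one-step side branch.

**Three steps most likely to fail, with fallbacks**

Step 5 (risk: the hydroxy ester 6 lactonises to a dihydrocoumarin under MgCl2/Et3N at reflux, or the very electron-rich ring over-reacts with formaldehyde). The fallback sets out from 5 and comes back at 8. The same magnesium-mediated ortho-formylation is run one stage earlier on the E-acrylate, whose trans geometry makes lactonisation impossible and whose acrylate tempers the ring. This gives methyl (E)-3-[3-formyl-2-hydroxy-6-methoxy-4-(methoxymethoxy)phenyl]prop-2-enoate F1. Only its C=C is then saturated with H2 over Pd/C poisoned with diphenyl sulfide in EtOAc, which leaves the aryl aldehyde intact and delivers 8.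

Step 10 (risk: the hindered chalcone reacts sluggishly with the iodane, or the TsOH formed strips the MOM group before the aryl shift and the free phenol is oxidised). The fallback sets out from 15 and comes back at 16, replacing the oxidative aryl shift by an epoxide/acyl-shift sequence. Non-hydrolytic Weitz–Scheffer epoxidation (TBHP, DBU, CH2Cl2) gives racemic trans methyl 3-[2-(benzyloxy)-3-{3-[2,4-bis(benzyloxy)benzoyl]oxiran-2-yl}-6-methoxy-4-(methoxymethoxy)phenyl]propanoate F2. Brief BF3·OEt2 in CH2Cl2 at −20 °C opens the epoxide at the benzylic carbon and triggers a 1,2-aroyl shift to racemic methyl 3-[2-(benzyloxy)-3-{1-[2,4-bis(benzyloxy)phenyl]-1,3-dioxopropan-2-yl}-6-methoxy-4-(methoxymethoxy)phenyl]propanoate F3. HC(OMe)3/MeOH with catalytic PPTS converts its formyl group into the dimethyl acetal, which is 16.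

Step 11 (risk: the phenol ends up on the aldehyde carbon and gives the isomeric 3-aroylbenzofuran, or HFIP/TsOH erodes the benzyl ethers). The fallback sets out from 16 and comes back at 18, removing the ambiguity by making the formyl carbon non-electrophilic. 1,3-Propanedithiol and BF3·OEt2 in CH2Cl2 (−20 → 0 °C) exchange the dimethyl acetal for a dithiane and cleave the MOM ether, so the liberated phenol can only cyclodehydrate onto the ketone. This gives methyl 3-{4-(benzyloxy)-2-[2,4-bis(benzyloxy)phenyl]-3-(1,3-dithian-2-yl)-6-methoxy-1-benzofuran-5-yl}propanoate F4. The dithiane is then unmasked with MeI and CaCO3 in aqueous MeCN at 40 °C to give 18.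

**Further compounds**
F1 | step 5 | methyl (E)-3-[3-formyl-2-hydroxy-6-methoxy-4-(methoxymethoxy)phenyl]prop-2-enoate | COC(=O)/C=C/c1c(O)c(C=O)c(OCOC)cc1OC
F2 | step 10 | racemic trans methyl 3-[2-(benzyloxy)-3-{3-[2,4-bis(benzyloxy)benzoyl]oxiran-2-yl}-6-methoxy-4-(methoxymethoxy)phenyl]propanoate | COC(=O)CCc1c(OCc2ccccc2)c(C2OC2C(=O)c2ccc(OCc3ccccc3)cc2OCc2ccccc2)c(OCOC)cc1OC
F3 | step 10 | racemic methyl 3-[2-(benzyloxy)-3-{1-[2,4-bis(benzyloxy)phenyl]-1,3-dioxopropan-2-yl}-6-methoxy-4-(methoxymethoxy)phenyl]propanoate | COC(=O)CCc1c(OCc2ccccc2)c(C(C=O)C(=O)c2ccc(OCc3ccccc3)cc2OCc2ccccc2)c(OCOC)cc1OC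
F4 | step 11 | methyl 3-{4-(benzyloxy)-2-[2,4-bis(benzyloxy)phenyl]-3-(1,3-dithian-2-yl)-6-methoxy-1-benzofuran-5-yl}propanoate | COC(=O)CCc1c(OC)cc2oc(-c3ccc(OCc4ccccc4)cc3OCc3ccccc3)c(C3SCCCS3)c2c1OCc1ccccc1
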